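Readings and results stem from a simulated flask with constants of no real substance, noise included.

Tuesday's flask, at 118 °C, still holds 10.7% of its substrate after 8.00 min, although 1.3 equiv of partner was charged. We read this leftover as partner lost without making product. For 89.4% of product, that comes to 0.454 lost per one used: the waste ratio, partner lost per partner turned into product.

| flask | substrate | partner | temperature | remark | time |
|---|---|---|---|---|---|
| Thursday's | 0.0067 M | 1.3 equiv | 85 °C | run made earlier |  |
| Tuesday's | 0.015 M | 1.3 equiv | 118 °C | run made earlier |  |
| maple | 0.010 M | 1.30 equiv | 130 °C |  | 12 min |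
| cedar | 0.010 M | 1.30 equiv | 90 °C |  | 12 min |
| birch | 0.010 M | 1.30 equiv | 110 °C |  | 12 min |
| oak | 0.010 M | 1.30 equiv | 125 °C |  | 12 min |
| alder | 0.010 M | 1.30 equiv | 70 °C |  | 12 min |

| run | time / min | product / % | substrate / % |
|---|---|---|---|
| Thursday's | 5.00 | 25.2 | 75.2 |
| Thursday's | 10.0 | 58.6 | 41.5 |
| Thursday's | 15.0 | 77.0 | 23.6 |
| Thursday's | 20.0 | 85.5 | 14.5 |
| Thursday's | 30.0 | 92.4 | 7.2 |
| Tuesday's | 0.500 | 37.3 | 62.9 |
| Tuesday's | 1.00 | 70.6 | 29.3 |
| Tuesday's | 2.00 | 84.8 | 15.2 |
| Tuesday's | 4.00 | 88.6 | 11.3 |
| Tuesday's | 8.00 | 89.4 | 10.7 |

(readings scatter by 0.3 percentage points)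

1. all flasks from highest to lowest amount of product, in percent of the substrate charged, at 12 min (maple / cedar / birch / oak / alder)
2. the amount of product, in percent of the substrate charged of the flask you put first, at 12 min
3. the amount of product, in percent of the substrate charged of the flask you put last, at 12 min

Thursday's run shows what moves the rate. Its product gains 25.2% by 5.00 min, then more, 33 percentage points, by 10.0 min, so we take the rate as proportional to substrate, partner and product (autocatalysis). From the stretch 5.00 min to 10.0 min to the stretch 20.0 min to 30.0 min, the rate falls by a factor 9.68. Substrate accounts for a factor 5.38 and partner spent on product for 2.15, while the rise in product gives back 2.12. The remaining factor, 1.78, is accumulated slowing, which we read as lost partner. It gives Thursday a waste ratio of 0.202, lower than Tuesday's.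

Reaction carries two concentrations beyond partner, and we take the loss as first order, so the ratio should go as the inverse square of concentration. So corrected, it climbs by a factor 11.3 between the two temperatures, and we spread that evenly on a logarithmic scale. Where partner runs out first, as the limiting reagent, we reckon that product stops at the partner charge divided by one plus the ratio. At 0.010 M, our estimate gives maple a ratio of 2.46 and a ceiling of 37.5%; it puts oak's ceiling at 48.0% and birch's at 82.9%. Our ceiling for cedar, 115%, is more than the substrate charged, so we reckon cedar by its time instead. By the square of concentration, cedar's 12 min counts as 26.7 min on Thursday's clock, and cedar is warmer than Thursday's run, so we put cedar first and maple last, leaving alder unplaced.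

The forecast gave birch > cedar > oak > maple > alder, with 91% and 25%: “Hot flasks die early; the cold flask is still in its lag”.

The flasks give cedar > birch > alder > oak > maple, with cedar at 94.7%, maple at 39.4% and alder at 73.9%.

    substrate + partner + released group → product + 2 released group (k = 320 L² mol⁻² s⁻¹, Ea = 44.0 kJ mol⁻¹)
    substrate + partner → product + released group (k = 0.140 L mol⁻¹ s⁻¹, Ea = 52.0 kJ mol⁻¹)
    partner → decomposed reagent (k = 0.00320 s⁻¹, Ea = 125 kJ mol⁻¹)
    (constants at 110 °C)

Tuesday's 0.454, carried to maple, gave 2.46; maple's decomposed reagent over released group at 12.0 min is 2.30. The neighbouring flask is maple with 0.025 M of substrate, equivalents held. The inverse square takes our ratio to 0.394, a ceiling of 93.2%. That flask shows a ratio of 0.391 and holds 93.4% of product at 12.0 min, with 6.55% of substrate left.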